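**Plan**

Ring numbering used throughout: C1 carbinol, C2 (bears the CH2O ester carbon C7), C3 (=CH), C4, C5 (bears the side chain), C6 (CH2).

1. Cuts: the C7–O acyl bond and C1–H; the C(=CH2)–CH2 bond of the skipped diene (alkene–alkyne coupling of ring alkyne 14 with homoallylic alcohol 17); C2–C7 (Morita–Baylis–Hillman); the ring bond C5–C6.
2. Enabling feature: the C(=CH2) carbon on C5 is a masked alkyne carbon, so C5 is propargylic, and C6 is the α-carbon of the C1 carbonyl. An oxane whose ring oxygen joins C5 and C1 (2-ethynyl-6-methylidene oxane) can therefore ionize at C5–O as a Co2(CO)6-stabilized cation and return the C6=C1–O enolate to C5, turning the oxane into the carbocycle.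
3. Forward order: δ-lactone (oxane ring) → exocyclic enol ether → cyclohexanone by O→C ring contraction → C2=C3 by loss of a temporary C3 silyloxy group → CH2OH at C2 → side chain joined → C1 reduced → primary hydroxyl acylated.
4. Stereochemistry: a Ti/BINOL aldol sets the propargylic carbinol; anti reduction relays it to the temporary C3–O centre; that centre (and the ion-pair geometry) sets C5 in the key step; C5 sets C1 (Luche, cis); the tertiary carbinol is bought as (S)-2-methylglycidol.

Key step: step 5

Assumption: with (R)-BINOL the titanium catalyst of step 1 is taken to add the diene to the Re face of ynal 1, as with aromatic and unsaturated aldehydes; if the ynal responds with the opposite sense, (S)-BINOL is used and nothing else changes.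

**Route**

Step 1
Reactants: 1 3-(trimethylsilyl)prop-2-ynal; 2 1-methoxy-1,3-bis(trimethylsilyloxy)buta-1,3-diene
Product: 4 methyl (5R)-5-hydroxy-3-oxo-7-(trimethylsilyl)hept-6-ynoate, via O-silylated aldol adduct 3 (not isolated)
Conditions: Ti(OiPr)4 (8 mol%), (R)-BINOL (8 mol%), 4 Å molecular sieves, THF, −78 °C to rt; then 1 M HCl, THF, 0 °C
Reagents that add atoms: none
Why: Catalytic asymmetric vinylogous Mukaiyama aldol reaction in which the BINOL–titanium Lewis acid binds the ynal and the diene terminus adds to its Re face, setting the propargylic carbinol (5R) before acid removes the O-silyl groups.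

Step 2
Reactants: 4 methyl (5R)-5-hydroxy-3-oxo-7-(trimethylsilyl)hept-6-ynoate
Product: 6 (4R,6R)-4-hydroxy-6-[(trimethylsilyl)ethynyl]oxan-2-one, via anti-diol ester 5 (not isolated)
Conditions: Me4NBH(OAc)3, MeCN/AcOH, −30 °C; then PPTS (cat.), toluene, 60 °C
Reagents that add atoms: none
Why: Evans–Saksena reduction, in which the C5 hydroxyl binds the triacetoxyborohydride and delivers hydride through a chair to give the 1,3-anti diol (3R), which should lactonize under mild acid to the cis-4,6-disubstituted δ-lactone.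

Step 3
Reactants: 6 (4R,6R)-4-hydroxy-6-[(trimethylsilyl)ethynyl]oxan-2-one
Product: 7 (4R,6R)-4-(tert-butyldimethylsilyloxy)-6-[(trimethylsilyl)ethynyl]oxan-2-one
Conditions: TBSCl, imidazole, DMF, rt
Reagents that add atoms: tert-butyldimethylsilyl chloride, CC(C)(C)[Si](C)(C)Cl
Why: Standard silylation of the secondary alcohol, which installs the group that later steers the key step and then leaves to form the C2=C3 double bond.

Step 4
Reactants: 7 (4R,6R)-4-(tert-butyldimethylsilyloxy)-6-[(trimethylsilyl)ethynyl]oxan-2-one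
Product: 9 tert-butyl{[(2R,4R)-2-ethynyl-6-methylideneoxan-4-yl]oxy}dimethylsilane, via C-silylated enol ether 8 (not isolated)
Conditions: Cp2Ti(μ-Cl)(μ-CH2)AlMe2 (Tebbe reagent), pyridine, THF/toluene, −40 to 0 °C; then K2CO3, MeOH, rt
Reagents that add atoms: Tebbe reagent, C[Al-]1(C)C[Ti](C2C=CC=C2)(C2C=CC=C2)[Cl+]1
Why: Tebbe methylenation of the lactone carbonyl should give the exocyclic enol ether (low temperature and the silyl cap keep the titanium methylidene off the triple bond), and basic methanolysis, to which the enol ether is inert, then frees the terminal alkyne.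

Step 5
Reactants: 9 tert-butyl{[(2R,4R)-2-ethynyl-6-methylideneoxan-4-yl]oxy}dimethylsilane
Product: 11 hexacarbonyldicobalt complex of (3R,5S)-3-(tert-butyldimethylsilyloxy)-5-ethynylcyclohexan-1-one, via hexacarbonyldicobalt alkyne complex 10 (not isolated)
Conditions: Co2(CO)8, CH2Cl2, rt; then TiCl4, CH2Cl2, −78 to −30 °C
Reagents that add atoms: dicobalt octacarbonyl, O=C=[Co](=C=O)(=C=O)(=C=O)[Co](=C=O)(=C=O)(=C=O)=C=O
Why: Complexation turns the alkyne into a Co2(CO)6 cluster; TiCl4 then binds the ring oxygen, the C–O bond at the alkyne-bearing carbon (C5) ionizes to a Nicholas cation while the same oxygen leaves as the titanium enolate of the exocyclic enol ether, and the enolate methylene (C6) attacks the cation to give the cyclohexanone (net 1,3 O-to-C shift). The closest known reaction type is the Lewis-acid-promoted Nicholas-type O→C rearrangement of cobalt-complexed 6-alkynyl-2-methylidene oxanes to 3-alkynylcyclohexanones, a relative of the Petasis–Ferrier rearrangement. The carbocycle closes in a 6-(enolendo)-exo-trig mode. The new stereocentre C5 should be set cis to the C3 silyloxy group by a chair transition state with the bulky cluster and the silyl ether both equatorial, and direct collapse of the ion pair with retention from the cis-configured oxane leads to the same cis ketone, so the two limiting pathways converge. The step needs C- over O-recombination and capture faster than proton loss from the cation: O-closure only regenerates the enol ether whereas C–C formation is irreversible, and the tether holds the enolate within reach of the cation.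

Step 6
Reactants: 11 hexacarbonyldicobalt complex of (3R,5S)-3-(tert-butyldimethylsilyloxy)-5-ethynylcyclohexan-1-one
Product: 12 (3R,5S)-3-(tert-butyldimethylsilyloxy)-5-ethynylcyclohexan-1-one
Conditions: (NH4)2Ce(NO3)6, acetone, −10 °C
Reagents that add atoms: none
Why: Oxidative decomplexation of the cobalt cluster should release the alkyne without touching the ketone or the silyl ether at low temperature.

Step 7
Reactants: 12 (3R,5S)-3-(tert-butyldimethylsilyloxy)-5-ethynylcyclohexan-1-one
Product: 13 (5S)-5-ethynylcyclohex-2-en-1-one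
Conditions: DBU, CH2Cl2, rt
Reagents that add atoms: none
Why: E1cB elimination of the β-silyloxy group can only form the C2=C3 double bond, so the enone is regiodefined, and C5 carries no acidic hydrogen and keeps its configuration.

Step 8
Reactants: 13 (5S)-5-ethynylcyclohex-2-en-1-one
Product: 14 (5S)-5-ethynyl-2-(hydroxymethyl)cyclohex-2-en-1-one
Conditions: HCHO (37% aq.), DMAP (20 mol%), THF, rt
Reagents that add atoms: formaldehyde, C=O
Why: Morita–Baylis–Hillman hydroxymethylation, in which DMAP adds to C3, the enolate adds to formaldehyde at C2 and DMAP is expelled, so C7 is installed without touching C5.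

Step 9
Reactants: 15 [(2S)-2-methyloxiran-2-yl]methanol
Product: 16 (2R)-2-methylpent-4-ene-1,2-diol
Conditions: vinylmagnesium bromide (3 equiv), CuI (10 mol%), THF, −30 to 0 °C
Reagents that add atoms: vinylmagnesium bromide, C=C[Mg]Br
Why: Copper-catalysed Grignard opening of the epoxide at its unsubstituted CH2 leaves the quaternary stereocentre untouched (the descriptor changes from S to R only through the priority rules).

Step 10
Reactants: 16 (2R)-2-methylpent-4-ene-1,2-diol
Product: 17 (2R)-2-hydroxy-2-methylpent-4-en-1-yl 2-methylpropanoate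
Conditions: isobutyryl chloride, pyridine, CH2Cl2, 0 °C
Reagents that add atoms: 2-methylpropanoyl chloride, CC(C)C(=O)Cl
Why: Acylation is expected at the primary hydroxyl only, since the tertiary alcohol is inert under these conditions.

Step 11
Reactants: 14 (5S)-5-ethynyl-2-(hydroxymethyl)cyclohex-2-en-1-one; 17 (2R)-2-hydroxy-2-methylpent-4-en-1-yl 2-methylpropanoate
Product: 18 (2R,3E)-2-hydroxy-6-[(1S)-4-(hydroxymethyl)-5-oxocyclohex-3-en-1-yl]-2-methylhepta-3,6-dien-1-yl 2-methylpropanoate
Conditions: [CpRu(MeCN)3]PF6 (10 mol%), acetone, rt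
Reagents that add atoms: none
Why: Ruthenium-catalysed alkene–alkyne coupling (Alder-ene type) through a ruthenacyclopentene, in which the α-branched ring substituent of the alkyne sits remote from the metal so that the internal alkyne carbon bonds to the terminal alkene carbon, and β-hydride elimination from the allylic CH2 of 17 gives the 1,1-disubstituted alkene and the E-configured skipped diene.

Step 12
Reactants: 18 (2R,3E)-2-hydroxy-6-[(1S)-4-(hydroxymethyl)-5-oxocyclohex-3-en-1-yl]-2-methylhepta-3,6-dien-1-yl 2-methylpropanoate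
Product: 19 (2R,3E)-2-hydroxy-6-[(1S,5S)-5-hydroxy-4-(hydroxymethyl)cyclohex-3-en-1-yl]-2-methylhepta-3,6-dien-1-yl 2-methylpropanoate
Conditions: NaBH4, CeCl3·7H2O, MeOH, −78 °C
Reagents that add atoms: none
Why: Luche 1,2-reduction, in which axial hydride attack on the half-chair that holds the C5 substituent equatorial should give the cis (1S) allylic alcohol, as in the carvone to cis-carveol reduction, while the ester and the alkenes are untouched.

Step 13
Reactants: 19 (2R,3E)-2-hydroxy-6-[(1S,5S)-5-hydroxy-4-(hydroxymethyl)cyclohex-3-en-1-yl]-2-methylhepta-3,6-dien-1-yl 2-methylpropanoate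
Product: 20 {(4S,6S)-6-hydroxy-4-[(4E,6R)-6-hydroxy-6-methyl-7-(2-methylpropanoyloxy)hepta-1,4-dien-2-yl]cyclohex-1-en-1-yl}methyl 2-methylpropanoate (target)
Conditions: isobutyryl chloride (1.05 equiv), 2,4,6-collidine, CH2Cl2, −78 to −40 °C
Reagents that add atoms: 2-methylpropanoyl chloride, CC(C)C(=O)Cl
Why: Low-temperature acylation with a hindered base should take the primary allylic hydroxyl in preference to the flanked secondary allylic hydroxyl and the tertiary hydroxyl.

**Compound list**

1 | 3-(trimethylsilyl)prop-2-ynal | C[Si](C)(C)C#CC=O | starting material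
2 | 1-methoxy-1,3-bis(trimethylsilyloxy)buta-1,3-diene | COC(O[Si](C)(C)C)=CC(=C)O[Si](C)(C)C | starting material
3 | methyl (5R)-3-oxo-7-(trimethylsilyl)-5-(trimethylsilyloxy)hept-6-ynoate | C[Si](C)(C)C#C[C@H](O[Si](C)(C)C)CC(=O)CC(=O)OC | intermediate
4 | methyl (5R)-5-hydroxy-3-oxo-7-(trimethylsilyl)hept-6-ynoate | C[Si](C)(C)C#C[C@H](O)CC(=O)CC(=O)OC | intermediate
5 | methyl (3R,5R)-3,5-dihydroxy-7-(trimethylsilyl)hept-6-ynoate | C[Si](C)(C)C#C[C@H](O)C[C@@H](O)CC(=O)OC | intermediate
6 | (4R,6R)-4-hydroxy-6-[(trimethylsilyl)ethynyl]oxan-2-one | C[Si](C)(C)C#C[C@H]1C[C@@H](O)CC(=O)O1 | intermediate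
7 | (4R,6R)-4-(tert-butyldimethylsilyloxy)-6-[(trimethylsilyl)ethynyl]oxan-2-one | C[Si](C)(C)C#C[C@H]1C[C@@H](O[Si](C)(C)C(C)(C)C)CC(=O)O1 | intermediate
8 | tert-butyldimethyl{[(2R,4R)-6-methylidene-2-[(trimethylsilyl)ethynyl]oxan-4-yl]oxy}silane | C[Si](C)(C)C#C[C@H]1C[C@@H](O[Si](C)(C)C(C)(C)C)CC(=C)O1 | intermediate
9 | tert-butyl{[(2R,4R)-2-ethynyl-6-methylideneoxan-4-yl]oxy}dimethylsilane | C#C[C@H]1C[C@@H](O[Si](C)(C)C(C)(C)C)CC(=C)O1 | intermediate
10 | hexacarbonyldicobalt complex of the alkyne of 9 | C12[Co]3(=C=O)(=C=O)(=C=O)[Co]1(=C=O)(=C=O)(=C=O)C23[C@H]4C[C@@H](O[Si](C)(C)C(C)(C)C)CC(=C)O4 | intermediate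
11 | hexacarbonyldicobalt complex of (3R,5S)-3-(tert-butyldimethylsilyloxy)-5-ethynylcyclohexan-1-one | C12[Co]3(=C=O)(=C=O)(=C=O)[Co]1(=C=O)(=C=O)(=C=O)C23[C@H]4C[C@@H](O[Si](C)(C)C(C)(C)C)CC(=O)C4 | intermediate
12 | (3R,5S)-3-(tert-butyldimethylsilyloxy)-5-ethynylcyclohexan-1-one | C#C[C@H]1C[C@@H](O[Si](C)(C)C(C)(C)C)CC(=O)C1 | intermediate
13 | (5S)-5-ethynylcyclohex-2-en-1-one | C#C[C@H]1CC=CC(=O)C1 | intermediate
14 | (5S)-5-ethynyl-2-(hydroxymethyl)cyclohex-2-en-1-one | C#C[C@H]1CC=C(CO)C(=O)C1 | intermediate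
15 | [(2S)-2-methyloxiran-2-yl]methanol ((S)-2-methylglycidol) | C[C@]1(CO)CO1 | starting material
16 | (2R)-2-methylpent-4-ene-1,2-diol | C=CC[C@@](C)(O)CO | intermediate
17 | (2R)-2-hydroxy-2-methylpent-4-en-1-yl 2-methylpropanoate | C=CC[C@@](C)(O)COC(=O)C(C)C | intermediate
18 | (2R,3E)-2-hydroxy-6-[(1S)-4-(hydroxymethyl)-5-oxocyclohex-3-en-1-yl]-2-methylhepta-3,6-dien-1-yl 2-methylpropanoate | C=C(C/C=C/[C@@](C)(O)COC(=O)C(C)C)[C@H]1CC=C(CO)C(=O)C1 | intermediate
19 | (2R,3E)-2-hydroxy-6-[(1S,5S)-5-hydroxy-4-(hydroxymethyl)cyclohex-3-en-1-yl]-2-methylhepta-3,6-dien-1-yl 2-methylpropanoate | C=C(C/C=C/[C@@](C)(O)COC(=O)C(C)C)[C@H]1CC=C(CO)[C@@H](O)C1 | intermediate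
20 | {(4S,6S)-6-hydroxy-4-[(4E,6R)-6-hydroxy-6-methyl-7-(2-methylpropanoyloxy)hepta-1,4-dien-2-yl]cyclohex-1-en-1-yl}methyl 2-methylpropanoate | C=C(C/C=C/[C@@](C)(O)COC(=O)C(C)C)[C@H]1CC=C(COC(=O)C(C)C)[C@@H](O)C1 | target

**Count and risks**

Total step count: 13. Longest linear sequence: 11 steps (steps 1–8 and 11–13).

Steps most likely to fail:

Step 5. What may go wrong: incomplete facial control in the capture of the fluxional cobalt-stabilized cation, and loss of a proton from the cation to an enyne before the enolate closes. Any trans-3,5 ketone would become the enantiomer of 13 after step 7, so it has to be removed by chromatography at the stage of 12. Fallback: the C5–C6 bond is made first and intermolecularly under iminium catalysis, and the ring is then closed by aldol condensation; it sets out from 1 and comes back to the route at 13. Wittig reaction of 1 with Ph3P=CHCHO (toluene, 60 °C) should give (2E)-5-(trimethylsilyl)pent-2-en-4-ynal F1. Conjugate addition of tert-butyl 3-oxobutanoate to F1 under catalysis by a diphenylprolinol trimethylsilyl ether (the enantiomer that leads to 5S), followed by TsOH in toluene at 80 °C (aldol condensation and loss of the tert-butyl ester as isobutene and CO2), should give (5S)-5-[(trimethylsilyl)ethynyl]cyclohex-2-en-1-one F2. K2CO3 in MeOH at 0 °C then removes the silyl group to give 13.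

Step 11. What may go wrong: carbon–carbon bond formation at the terminal instead of the internal alkyne carbon (linear 1,4-diene), or oligomerization of the alkyne. Fallback: the 1,1-disubstituted alkene is fixed as a vinylstannane and joined to the side chain by Stille coupling through a π-allyl complex; it sets out from 12 and 17 and comes back to the route at 18.
- Markovnikov hydrostannation of 12 (Bu3SnH, Mo(CO)3(CNtBu)3 cat., THF, 55 °C) should give (3R,5S)-3-(tert-butyldimethylsilyloxy)-5-[1-(tributylstannyl)ethenyl]cyclohexan-1-one F3.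
- Allylic hydroxylation of 17 (SeO2 cat., t-BuOOH, CH2Cl2) should give (2S,3RS)-2,3-dihydroxy-2-methylpent-4-en-1-yl 2-methylpropanoate F4, and acetylation of its secondary hydroxyl (Ac2O, pyridine, 0 °C) gives (2S,3RS)-3-acetoxy-2-hydroxy-2-methylpent-4-en-1-yl 2-methylpropanoate F5.
- Stille coupling of F3 with F5 (Pd2(dba)3, LiCl, DMF, rt) places the vinyl group on the unsubstituted allyl terminus and should give (2R,3E)-6-[(1S,3R)-3-(tert-butyldimethylsilyloxy)-5-oxocyclohexyl]-2-hydroxy-2-methylhepta-3,6-dien-1-yl 2-methylpropanoate F6.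
- DBU elimination as in step 7 gives (2R,3E)-2-hydroxy-2-methyl-6-[(1S)-5-oxocyclohex-3-en-1-yl]hepta-3,6-dien-1-yl 2-methylpropanoate F7, and hydroxymethylation of F7 as in step 8 gives 18.

Step 4. What may go wrong: transfer of the titanium methylidene to the triple bond instead of the lactone carbonyl, and acid-induced migration of the exocyclic double bond into the ring. Fallback: the enol ether is made without a titanium carbene, by iodoetherification and elimination; it sets out from 7 and comes back to the route at 9 (through 8). Reduction of 7 with i-Bu2AlH (CH2Cl2, −78 °C) should give (4R,6R)-4-(tert-butyldimethylsilyloxy)-6-[(trimethylsilyl)ethynyl]oxan-2-ol F8. Wittig methylenation (Ph3PCH3Br, KN(SiMe3)2, THF) gives (3R,5S)-5-(tert-butyldimethylsilyloxy)-1-(trimethylsilyl)oct-7-en-1-yn-3-ol F9. 6-Exo iodoetherification (I2, NaHCO3, MeCN) gives tert-butyl{[(2RS,4R,6R)-2-(iodomethyl)-6-[(trimethylsilyl)ethynyl]oxan-4-yl]oxy}dimethylsilane F10. Elimination of hydrogen iodide (DBU, toluene, 80 °C) gives 8, which is desilylated with K2CO3 in MeOH as in step 4 to give 9.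

Further compounds
F1 | step 5 | (2E)-5-(trimethylsilyl)pent-2-en-4-ynal | C[Si](C)(C)C#C/C=C/C=O
F2 | step 5 | (5S)-5-[(trimethylsilyl)ethynyl]cyclohex-2-en-1-one | C[Si](C)(C)C#C[C@H]1CC=CC(=O)C1
F3 | step 11 | (3R,5S)-3-(tert-butyldimethylsilyloxy)-5-[1-(tributylstannyl)ethenyl]cyclohexan-1-one | CCCC[Sn](CCCC)(CCCC)C(=C)[C@H]1C[C@@H](O[Si](C)(C)C(C)(C)C)CC(=O)C1
F4 | step 11 | (2S,3RS)-2,3-dihydroxy-2-methylpent-4-en-1-yl 2-methylpropanoate | C=CC(O)[C@@](C)(O)COC(=O)C(C)C
F5 | step 11 | (2S,3RS)-3-acetoxy-2-hydroxy-2-methylpent-4-en-1-yl 2-methylpropanoate | C=CC(OC(C)=O)[C@@](C)(O)COC(=O)C(C)C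
F6 | step 11 | (2R,3E)-6-[(1S,3R)-3-(tert-butyldimethylsilyloxy)-5-oxocyclohexyl]-2-hydroxy-2-methylhepta-3,6-dien-1-yl 2-methylpropanoate | C=C(C/C=C/[C@@](C)(O)COC(=O)C(C)C)[C@H]1C[C@@H](O[Si](C)(C)C(C)(C)C)CC(=O)C1
F7 | step 11 | (2R,3E)-2-hydroxy-2-methyl-6-[(1S)-5-oxocyclohex-3-en-1-yl]hepta-3,6-dien-1-yl 2-methylpropanoate | C=C(C/C=C/[C@@](C)(O)COC(=O)C(C)C)[C@H]1CC=CC(=O)C1
F8 | step 4 | (4R,6R)-4-(tert-butyldimethylsilyloxy)-6-[(trimethylsilyl)ethynyl]oxan-2-ol | C[Si](C)(C)C#C[C@H]1C[C@@H](O[Si](C)(C)C(C)(C)C)CC(O)O1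
F9 | step 4 | (3R,5S)-5-(tert-butyldimethylsilyloxy)-1-(trimethylsilyl)oct-7-en-1-yn-3-ol | C[Si](C)(C)C#C[C@H](O)C[C@@H](O[Si](C)(C)C(C)(C)C)CC=C
F10 | step 4 | tert-butyl{[(2RS,4R,6R)-2-(iodomethyl)-6-[(trimethylsilyl)ethynyl]oxan-4-yl]oxy}dimethylsilane | C[Si](C)(C)C#C[C@H]1C[C@@H](O[Si](C)(C)C(C)(C)C)CC(CI)O1
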